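# Proposed synthesis of 7-hydroxy-6-methoxy-3-[(6-methoxy-2-oxochromen-7-yl)oxy]chromen-2-one (23) by benzannulation on a coumarin-3-yl ynol ether

## Analysis of the target

- Target 23 consists of two coumarin (benzo-α-pyranone) bicycles, four rings in all, held together by a single oxygen that joins C3 of the unprimed coumarin to C7' of the primed one.
- Both halves carry the same 6-methoxy-7-oxygen pattern. The unprimed half has a free C7 hydroxyl; the primed half has its C7' oxygen in the ether bridge.
- There is no stereocentre. Every problem is one of regiochemistry and chemoselectivity.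
- The sensitive groups are:
  - the two lactones, which open with hydroxide, alkoxide or strong nucleophiles;
  - the free C7 phenol;
  - the enol-ether C3–O bond;
  - the unsubstituted C3'=C4' alkene, which is open to hydrogenation and conjugate addition.
- The hard bond is C3–O–C7'. It joins an enol-type oxygen on an electron-poor lactone to an electron-rich aryl carbon flanked by a methoxy group. That carbon is not a site for nucleophilic aromatic substitution, and the two oxygenated benzene rings are too alike for a late substitution to tell them apart.
- The strategy rests on the benzene ring of the primed unit. Its carbons C8a', C8', C7' and C6' carry, in this order, O1', hydrogen, the ether oxygen and the methoxy group, so the two ring oxygens on C8a' and C7' are meta and the methoxy group sits next to the ether oxygen.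
- That sequence is what the union of an α-methoxy vinylketene with an oxygen-polarised alkyne delivers. The primed arene can therefore be built onto the ether oxygen, instead of the oxygen being attached to a finished arene.

## Retrosynthetic reasoning

**23 from 22.** The C7 hydroxyl is masked as a benzyl ether, so the last cut is the O–CH2Ph bond. A free phenol would compete in the O-alkynylation and would add to ketenes. A benzyl ether survives heat, anhydrous acid and weak base. Its removal by a Lewis acid with a cation scavenger leaves the methyl ethers, both lactones and the C3'=C4' alkene alone.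

**22 from 19 and 20.** The primed pyranone is removed by cutting C4'–C4a' and O1'–C2'. Its three carbons are those of propiolate 20, and what remains is phenol 19, whose hydroxyl is the future O1'. The forward reaction must add the arene across the alkyne at the carbon ortho to the hydroxyl and para to the C7' oxygen. The other ortho carbon lies between two oxygens and is hindered. The (Z)-cinnamate 21 then lactonises. Putting this ring on last means the benzannulation only has to deliver a simple phenol, and the reactive C3'=C4' alkene is not carried through earlier steps.

**19 from 18.** The C8'–H bond is traced back to a C8'–Si bond. The silyl group is needed earlier to make the ynol ether stable and isolable. It leaves by ipso protonation because C8' is flanked by two oxygens.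

**18 from 10 and 13 (the key disconnection).** The benzene ring of the primed unit is cut at C8a'–C8' and C7'–C6'.
- The two-carbon piece (C8' with silicon, C7' with the ether oxygen) is ynol ether 10.
- The four-carbon piece (C8a', C4a', C5', C6' with its methoxy group) is cyclobutenone 13, the thermal source of vinylketene 14.
- The cut is made here and not at either C–O bond of the bridge because those are the bonds hardest to form. With the oxygen on C3 from the start, no aryl C–O coupling is required.
- The forward reaction needs one orientation in the ketene–alkyne addition. The cascade then runs through 15, 16 and 17 to the phenol.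

**10 from 8 and 9.** The O–C(sp) bond is cut. Enol 8 has a single free hydroxyl, so alkynylation with bromoalkyne 9 has no site-selectivity issue. The forward reaction is a copper-catalysed C–O coupling under conditions mild enough for the lactone.

**8 from 6, 6 from 2 and 3, 2 from 1.** The unprimed pyranone is opened at C3–C4 and O1–C2. The aldehyde carbon of 2 becomes C4. N-acetylglycine 3 supplies C2 and C3 with a heteroatom already on C3. The nitrogen of 6 is exchanged for oxygen by hydrolysis through amine 7. Aldehyde 2 comes from 1 by benzylation of the hydroxyl para to the formyl group.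

**13 from 12, 12 from 11.** The methyl–oxygen bond of the enol ether is cut, leading to dione 12, which comes from the bis-silyl enediol ether 11 by oxidative desilylation.

## Alternatives that were turned down

**Alternative 1: three-component carbenoid route.**
- *Disconnection:* C3–O and C3–C4 of the unprimed pyranone.
  - Ethyl diazoacetate A2 supplies C2 and C3.
  - 7-Hydroxy-6-methoxychromen-2-one A3 brings the whole primed half through its phenol oxygen.
  - 4-Formyl-6-methoxy-1,3-phenylene diacetate A4 supplies C4 with its arene.
- *Forward key step:* under a dirhodium tetracarboxylate catalyst the carbenoid from A2 takes the phenol oxygen of A3. The oxonium ylide is to be intercepted by the aldehyde of A4 before its proton shifts. This gives hydroxy ester A1 (racemic; both stereocentres disappear on dehydration). Dehydration, deacetylation and lactonisation follow.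
- *For it:* it is highly convergent. The primed coumarin is used intact. The difficult C3–O bond is made by a mild O–H insertion. On step count and on forming the ether bond it is stronger than the chosen route.
- *Against it:* the ylide from a phenol carries an acidic proton and collapses by a fast intramolecular 1,2-shift. An acceptor-only carbenoid gives a short-lived ylide. A4 is an electron-rich, ortho-substituted aldehyde and so a poor trap. Plain O–H insertion should therefore dominate, and nothing in the substrates biases the race.
- *Comparison:* the chosen route takes more steps. In exchange its key bond formation is oriented by the polarisation of the two partners and does not depend on winning a kinetic competition.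

**Alternative 2: photo-oxidative lactonisation.**
- *Disconnection:* O1'–C8a' of the primed pyranone, leading back to the 4-aryloxy-3-methoxycinnamic acid A6.
- *Forward key step:* visible light, a flavin photocatalyst and air isomerise the (E)-acid to the (Z)-acid. The arene is then oxidised and the carboxylate attacks the carbon para to the methoxy group. This closes the primed lactone to acetate A5, which needs only deacetylation.
- *For it:* the end-game is the shortest of all. It uses a C–H bond and no prefunctionalised arene. The site para to methoxy is the electronically favoured one. On end-game step count and atom economy it is stronger.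
- *Against it:* the key step does nothing for the C3–O–aryl bond. A6 still has to be made by O-arylating a 3-hydroxycoumarin, which is the unsolved problem. The 3-aryloxycoumarin in A6 absorbs in the same region and is an electron-rich alkene, prone to photodimerisation and oxidative cleavage under the reaction conditions.
- *Comparison:* the chosen route removes the ether problem by growing the arene on the ether oxygen. The price is a thermal cascade that has not been demonstrated on this substrate class.

**Alternative 3: Baeyer–Villiger ring expansion.**
- *Disconnection:* O1–C8a of the unprimed lactone, through oxygen insertion into the 2-aryloxyindan-1-one A8.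
- *Forward key step:* a peracid adds to the ketone and the aryl carbon, which is para to a methoxy group, migrates to oxygen. This gives dihydrocoumarin A7 (racemic; its stereocentre is removed by the later dehydrogenation).
- *For it:* the ether bond is made by displacement of an alpha-halo ketone with phenol A3. This is the most dependable C–O bond formation among the four routes, and on that point it is stronger.
- *Against it:* the competing migrating group is the secondary carbon bearing the aryloxy oxygen, and alpha-oxygenated carbons migrate very well, so insertion on the wrong side is a real risk. A7 is also at the wrong oxidation level and needs a C3–C4 dehydrogenation. With the indanone synthesis the step count is no lower than in the chosen route.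
- *Comparison:* the chosen route needs no redox correction and its regiochemistry follows from polarisation, not from a migratory preference. It is more speculative in its key step.

Key step: step 7

Assumption: unprimed locants refer to the coumarin that carries the C7 hydroxyl and primed locants to the coumarin bound through O7'; 9 and 11 are taken as purchased, and 13, being volatile and heat-sensitive, is carried forward as a cold solution.

## Route

Step 1
Reactants: 1 2,4-dihydroxy-5-methoxybenzaldehyde
Product: 2 4-(benzyloxy)-2-hydroxy-5-methoxybenzaldehyde
Conditions: BnBr, NaHCO3, MeCN, 80 °C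
Reagents that add atoms: benzyl bromide, BrCc1ccccc1
Why: Williamson etherification; the C2 hydroxyl is held in a hydrogen bond to the formyl group and is less acidic than the C4 hydroxyl para to the aldehyde, so the weak base should ionise and benzylate only the C4 oxygen.

Step 2
Reactants: 2 4-(benzyloxy)-2-hydroxy-5-methoxybenzaldehyde; 3 N-acetylglycine
Product: 6 3-acetamido-7-(benzyloxy)-6-methoxychromen-2-one, via 2-methyloxazol-5(4H)-one 4 (not isolated), via arylidene azlactone 5 (not isolated)
Conditions: Ac2O, NaOAc, 110 °C
Reagents that add atoms: none
Why: Erlenmeyer–Plöchl azlactone condensation followed by lactonisation; 3 is cyclodehydrated to azlactone 4, which condenses with the aldehyde carbon (future C4) to the O-acetylated arylidene azlactone 5, and acetate-mediated acyl transfer frees the phenoxide, which opens the azlactone carbonyl after alkene equilibration and closes the pyranone with nitrogen left on C3.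

Step 3
Reactants: 6 3-acetamido-7-(benzyloxy)-6-methoxychromen-2-one
Product: 8 7-(benzyloxy)-3-hydroxy-6-methoxychromen-2-one, via 3-aminocoumarin 7 (not isolated)
Conditions: 3 M aq. HCl, 1,4-dioxane, 90 °C
Reagents that add atoms: water, O
Why: Acid hydrolysis of an enamide, the standard passage from 3-acetamidocoumarins to 3-hydroxycoumarins; the amide is cleaved to amine 7, whose imine tautomer is hydrolysed to the alpha-keto lactone, which rests as enol 8, and the benzyl ether on the electron-poor coumarin ring should last at this acid strength.

Step 4
Reactants: 8 7-(benzyloxy)-3-hydroxy-6-methoxychromen-2-one; 9 (bromoethynyl)triisopropylsilane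
Product: 10 7-(benzyloxy)-6-methoxy-3-{[(triisopropylsilyl)ethynyl]oxy}chromen-2-one
Conditions: CuI (10 mol%), 1,10-phenanthroline (20 mol%), K3PO4, PhMe, 90 °C
Reagents that add atoms: none
Why: Proposed new method: the enolic hydroxyl of 8 should form a monovalent copper aryloxide, add oxidatively to the C–Br bond of 9 to give a trivalent copper alkynyl aryloxide and eliminate reductively to the C(sp)–O bond; a competing base-mediated addition of the oxygen to the bromine-bearing carbon would give a 1-bromo enol ether that loses HBr to the same product; the closest known reaction types are the copper-catalysed N-alkynylation of amides with bromoalkynes and the copper-mediated coupling of phenols with 1,1-dibromoalkenes to aryl ynol ethers.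

Step 5
Reactants: 11 1,2-bis(trimethylsilyloxy)cyclobutene
Product: 12 cyclobutane-1,2-dione
Conditions: Br2, pentane, −60 °C to rt
Reagents that add atoms: none
Why: Oxidative desilylation of an enediol bis(silyl ether); bromine adds to the electron-rich alkene and both silyl groups leave as the bromosilane, a known preparation of this dione that avoids the base and water the strained dione does not tolerate.

Step 6
Reactants: 12 cyclobutane-1,2-dione
Product: 13 2-methoxycyclobut-2-en-1-one
Conditions: KN(SiMe3)2, THF–DMPU, −78 °C (12 added slowly); MeOTf, −78 to −20 °C; taken up cold in PhMe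
Reagents that add atoms: methyl trifluoromethanesulfonate, COS(=O)(=O)C(F)(F)F
Why: O-alkylation of a 1,2-diketone enolate, as in the formation of diosphenol methyl ethers; the hindered non-nucleophilic amide gives the potassium enolate, and a hard methylating agent in a dipolar medium should attack oxygen and not carbon.

Step 7
Reactants: 10 7-(benzyloxy)-6-methoxy-3-{[(triisopropylsilyl)ethynyl]oxy}chromen-2-one; 13 2-methoxycyclobut-2-en-1-one
Product: 18 7-(benzyloxy)-3-[3-hydroxy-6-methoxy-2-(triisopropylsilyl)phenoxy]-6-methoxychromen-2-one, via methoxy(vinyl)ketene 14 (not isolated), via vinylcyclobutenone 15 (not isolated), via dienylketene 16 (not isolated), via cyclohexadienone 17 (not isolated)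
Conditions: PhMe, 80 °C then 110 °C, sealed tube; 13 (2–3 equiv) added in portions
Reagents that add atoms: none
Why: Proposed new method: on heating, 13 should open by 4π electrocyclic cleavage of its C1–C4 bond to methoxy(vinyl)ketene 14, and ynol ether 10, whose oxygen makes the silyl-bearing carbon nucleophilic, should add to the ketene C=C in a (2+2) cycloaddition in which the ketene carbonyl carbon bonds to the silylated carbon (C8a'–C8') and the methoxy-bearing carbon bonds to the aryloxy carbon (C7'–C6'), giving vinylcyclobutenone 15. A second 4π opening, with the donor methoxy group turning outward and the vinyl group inward, should give (Z)-dienylketene 16. The benzene ring of the primed unit is then closed by thermal disrotatory 6π electrocyclisation of 16, carbonyl carbon to vinyl terminus, to cyclohexadienone 17, which tautomerises to phenol 18. The closest known reaction type is the Danheiser benzannulation of cyclobutenones with alkoxy- and silyloxyalkynes; new here are an aryl ynol ether of an enol and an alpha-methoxycyclobutenone. No stereocentre is formed. The step needs a single orientation in the (2+2) addition, and the polarisation of 10 by oxygen, helped by silicon stabilising positive charge on the oxygen-bearing carbon in the transition state, secures it, so hydroxyl, silyl, coumarinyloxy and methoxy land on four adjacent carbons in the order the target requires. The bulky silyl group beside the new hydroxyl should also shield the product phenol from acylation by excess ketene.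

Step 8
Reactants: 18 7-(benzyloxy)-3-[3-hydroxy-6-methoxy-2-(triisopropylsilyl)phenoxy]-6-methoxychromen-2-one
Product: 19 7-(benzyloxy)-3-(5-hydroxy-2-methoxyphenoxy)-6-methoxychromen-2-one
Conditions: TFA, CH2Cl2, 0 °C to rt
Reagents that add atoms: none
Why: Protodesilylation by ipso substitution; C8' is ortho to the free hydroxyl and ortho to the aryloxy oxygen, so protonation at the silicon-bearing carbon is fast and the beta-silyl arenium ion loses silicon to trifluoroacetate, while the benzyl ether and both ether links are stable to anhydrous acid at room temperature.

Step 9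
Reactants: 19 7-(benzyloxy)-3-(5-hydroxy-2-methoxyphenoxy)-6-methoxychromen-2-one; 20 ethyl propiolate
Product: 22 7-(benzyloxy)-6-methoxy-3-[(6-methoxy-2-oxochromen-7-yl)oxy]chromen-2-one, via (Z)-cinnamate 21 (not isolated)
Conditions: Pd(OAc)2 (5 mol%), TFA–CH2Cl2, rt
Reagents that add atoms: none
Why: Pd(OAc)2-catalysed hydroarylation of an alkynoate by an electron-rich phenol (Fujiwara-type, a Pechmann-like coumarin synthesis); the arene adds trans across 20 at the carbon ortho to the hydroxyl and para to the C7' oxygen, the other ortho carbon being wedged between two oxygens, and (Z)-cinnamate 21 lactonises with loss of ethanol, while the deactivated rings of the existing coumarin do not compete.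

Step 10
Reactants: 22 7-(benzyloxy)-6-methoxy-3-[(6-methoxy-2-oxochromen-7-yl)oxy]chromen-2-one
Product: 23 7-hydroxy-6-methoxy-3-[(6-methoxy-2-oxochromen-7-yl)oxy]chromen-2-one
Conditions: BCl3, C6HMe5, CH2Cl2, −78 °C
Reagents that add atoms: none
Why: Lewis-acid debenzylation with a cation scavenger; BCl3 ionises the benzyl C–O bond at low temperature and pentamethylbenzene takes up the benzyl cation, so the methyl ethers, both lactones, the diaryl ether and the C3'=C4' alkene, which would be at risk under hydrogenolysis, are left untouched.

## Compound list

1 | 2,4-dihydroxy-5-methoxybenzaldehyde | COc1cc(C=O)c(O)cc1O | starting material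
2 | 4-(benzyloxy)-2-hydroxy-5-methoxybenzaldehyde | COc1cc(C=O)c(O)cc1OCc1ccccc1 | intermediate
3 | N-acetylglycine | CC(=O)NCC(=O)O | starting material
4 | 2-methyl-1,3-oxazol-5(4H)-one | CC1=NCC(=O)O1 | intermediate (not isolated)
5 | (4Z)-4-[2-(acetyloxy)-4-(benzyloxy)-5-methoxybenzylidene]-2-methyl-1,3-oxazol-5(4H)-one | CC1=N/C(=C\c2cc(OC)c(OCc3ccccc3)cc2OC(C)=O)C(=O)O1 | intermediate (not isolated)
6 | 3-acetamido-7-(benzyloxy)-6-methoxychromen-2-one | CC(=O)Nc1cc2cc(OC)c(OCc3ccccc3)cc2oc1=O | intermediate
7 | 3-amino-7-(benzyloxy)-6-methoxychromen-2-one | Nc1cc2cc(OC)c(OCc3ccccc3)cc2oc1=O | intermediate (not isolated)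
8 | 7-(benzyloxy)-3-hydroxy-6-methoxychromen-2-one | COc1cc2cc(O)c(=O)oc2cc1OCc1ccccc1 | intermediate
9 | (bromoethynyl)triisopropylsilane | CC(C)[Si](C#CBr)(C(C)C)C(C)C | starting material
10 | 7-(benzyloxy)-6-methoxy-3-{[(triisopropylsilyl)ethynyl]oxy}chromen-2-one | COc1cc2cc(OC#C[Si](C(C)C)(C(C)C)C(C)C)c(=O)oc2cc1OCc1ccccc1 | intermediate
11 | 1,2-bis(trimethylsilyloxy)cyclobutene | C[Si](C)(C)OC1=C(O[Si](C)(C)C)CC1 | starting material
12 | cyclobutane-1,2-dione | O=C1CCC1=O | intermediate
13 | 2-methoxycyclobut-2-en-1-one | COC1=CCC1=O | intermediate
14 | 2-methoxybuta-1,3-dien-1-one (methoxy(vinyl)ketene) | COC(C=C)=C=O | intermediate (not isolated)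
15 | 3-{[7-(benzyloxy)-6-methoxy-2-oxochromen-3-yl]oxy}-4-ethenyl-4-methoxy-2-(triisopropylsilyl)cyclobut-2-en-1-one (racemic) | COC1(C=C)C(=O)C([Si](C(C)C)(C(C)C)C(C)C)=C1Oc1cc2cc(OC)c(OCc3ccccc3)cc2oc1=O | intermediate (not isolated)
16 | (3Z)-3-{[7-(benzyloxy)-6-methoxy-2-oxochromen-3-yl]oxy}-4-methoxy-2-(triisopropylsilyl)hexa-1,3,5-trien-1-one | O=C=C([Si](C(C)C)(C(C)C)C(C)C)/C(Oc1cc2cc(OC)c(OCc3ccccc3)cc2oc1=O)=C(/OC)C=C | intermediate (not isolated)
17 | 3-{[7-(benzyloxy)-6-methoxy-2-oxochromen-3-yl]oxy}-4-methoxy-2-(triisopropylsilyl)cyclohexa-2,4-dien-1-one | COC1=CCC(=O)C([Si](C(C)C)(C(C)C)C(C)C)=C1Oc1cc2cc(OC)c(OCc3ccccc3)cc2oc1=O | intermediate (not isolated)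
18 | 7-(benzyloxy)-3-[3-hydroxy-6-methoxy-2-(triisopropylsilyl)phenoxy]-6-methoxychromen-2-one | COc1ccc(O)c([Si](C(C)C)(C(C)C)C(C)C)c1Oc1cc2cc(OC)c(OCc3ccccc3)cc2oc1=O | intermediate
19 | 7-(benzyloxy)-3-(5-hydroxy-2-methoxyphenoxy)-6-methoxychromen-2-one | COc1ccc(O)cc1Oc1cc2cc(OC)c(OCc3ccccc3)cc2oc1=O | intermediate
20 | ethyl propiolate | C#CC(=O)OCC | starting material
21 | ethyl (2Z)-3-(4-{[7-(benzyloxy)-6-methoxy-2-oxochromen-3-yl]oxy}-2-hydroxy-5-methoxyphenyl)prop-2-enoate | CCOC(=O)/C=C\c1cc(OC)c(Oc2cc3cc(OC)c(OCc4ccccc4)cc3oc2=O)cc1O | intermediate (not isolated)
22 | 7-(benzyloxy)-6-methoxy-3-[(6-methoxy-2-oxochromen-7-yl)oxy]chromen-2-one | COc1cc2cc(Oc3cc4oc(=O)ccc4cc3OC)c(=O)oc2cc1OCc1ccccc1 | intermediate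
23 | 7-hydroxy-6-methoxy-3-[(6-methoxy-2-oxochromen-7-yl)oxy]chromen-2-one | COc1cc2cc(Oc3cc4oc(=O)ccc4cc3OC)c(=O)oc2cc1O | target

## Step count and risk

Total step count: 10.
Longest linear sequence: 8 steps (1, 2, 3, 4, 7, 8, 9, 10). The two-step branch 5–6 joins at step 7.

Steps least certain to work:

**Step 7 (key step).**
- *What may go wrong:* the (2+2) addition may be too slow. The alkyne is shielded by the triisopropylsilyl group and its oxygen lone pair is shared with the coumarin enol system. Dimerisation and polymerisation of ketene 14 could then outrun the cycloaddition. Acylation of the product phenol by excess ketene is a second loss.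
- *Fallback (known chemistry):* it sets out from aldehyde 2 and comes back at 22. Purchased 7-hydroxy-6-methoxychromen-2-one (scopoletin, A3) is O-alkylated with tert-butyl bromoacetate (K2CO3, acetone) to tert-butyl [(6-methoxy-2-oxochromen-7-yl)oxy]acetate F1. The ester is cleaved with TFA to [(6-methoxy-2-oxochromen-7-yl)oxy]acetic acid F2. F2 is condensed with 2 under Perkin–Oglialoro conditions (Ac2O, Et3N, 120 °C), the established way to 3-aryloxycoumarins, to give 22, which is debenzylated as in step 10.

**Step 4.**
- *What may go wrong:* reductive homocoupling of the bromoalkyne, alkynylation at C4 of the ambident enolate, or failure of C–O reductive elimination from a weakly nucleophilic enolate. Opening of the lactone by phosphate at 90 °C is a further risk.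
- *Fallback (known chemistry):* it sets out from 8 and comes back at 19. Purchased 3-bromo-4-methoxyphenol is silylated (TBSCl, imidazole) to (3-bromo-4-methoxyphenoxy)(tert-butyl)dimethylsilane F3. Bromine–lithium exchange and borate quench (n-BuLi, B(OiPr)3, then aqueous NH4Cl) convert it into {5-[(tert-butyldimethylsilyl)oxy]-2-methoxyphenyl}boronic acid F4. F4 is coupled with 8 under Chan–Lam conditions (Cu(OAc)2, pyridine, 4 Å MS, CH2Cl2, air, rt) to 7-(benzyloxy)-3-{5-[(tert-butyldimethylsilyl)oxy]-2-methoxyphenoxy}-6-methoxychromen-2-one F5. Desilylation with TBAF/AcOH gives 19.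

**Step 6.**
- *What may go wrong:* self-condensation and ring contraction of the strongly electrophilic dione under base, methylation on carbon instead of oxygen, and loss of the volatile, thermally labile product on handling.
- *Fallback:* it avoids the cyclobutenone, sets out from 10 and comes back at 18. Horner–Wadsworth–Emmons reaction of purchased trimethyl 2-methoxyphosphonoacetate with acetaldehyde gives methyl (2Z)-2-methoxybut-2-enoate F6 (either alkene geometry serves). Saponification (LiOH) gives (2Z)-2-methoxybut-2-enoic acid F7, and oxalyl chloride with catalytic DMF gives (2Z)-2-methoxybut-2-enoyl chloride F8. Slow addition of F8 to 10 and Et3N in hot toluene generates ketene 14 by 1,4-dehydrochlorination, and the cascade of step 7 then leads to 18.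

**Step 9.**
- *What may go wrong:* poor site selectivity between the two carbons ortho to the hydroxyl, O-addition of the phenol to the alkynoate instead of C–C bond formation, and partial loss of the benzyl group in the acid.
- *Fallback:* it sets out from 19 and comes back at 22. Ortho-formylation (MgCl2, Et3N, paraformaldehyde, MeCN, reflux), which is directed by the magnesium phenoxide to the unhindered ortho carbon, gives 4-{[7-(benzyloxy)-6-methoxy-2-oxochromen-3-yl]oxy}-2-hydroxy-5-methoxybenzaldehyde F9. Wittig olefination with Ph3P=CHCO2Et in N,N-diethylaniline at reflux gives ethyl (2E)-3-(4-{[7-(benzyloxy)-6-methoxy-2-oxochromen-3-yl]oxy}-2-hydroxy-5-methoxyphenyl)prop-2-enoate F10, which isomerises thermally to 21 and lactonises to 22.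

**Step 3.**
- *What may go wrong:* cleavage of the benzyl ether in hot aqueous acid, or hydrolysis stopping at the amine stage.
- *Fallback:* it sets out from 2 and comes back at 8 without any amide hydrolysis. Acylation of 2 with acetoxyacetyl chloride (Et3N, CH2Cl2) gives 5-(benzyloxy)-2-formyl-4-methoxyphenyl (acetyloxy)acetate F11. Intramolecular aldol condensation (DBU, MeCN) closes it to 7-(benzyloxy)-6-methoxy-2-oxochromen-3-yl acetate F12, and the enol acetate is cleaved with K2CO3 in MeOH at 0 °C to give 8.

## Further compounds

F1 | step 7 | tert-butyl [(6-methoxy-2-oxochromen-7-yl)oxy]acetate | COc1cc2ccc(=O)oc2cc1OCC(=O)OC(C)(C)C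
F2 | step 7 | [(6-methoxy-2-oxochromen-7-yl)oxy]acetic acid | COc1cc2ccc(=O)oc2cc1OCC(=O)O
F3 | step 4 | (3-bromo-4-methoxyphenoxy)(tert-butyl)dimethylsilane | COc1ccc(O[Si](C)(C)C(C)(C)C)cc1Br
F4 | step 4 | {5-[(tert-butyldimethylsilyl)oxy]-2-methoxyphenyl}boronic acid | COc1ccc(O[Si](C)(C)C(C)(C)C)cc1B(O)O
F5 | step 4 | 7-(benzyloxy)-3-{5-[(tert-butyldimethylsilyl)oxy]-2-methoxyphenoxy}-6-methoxychromen-2-one | COc1ccc(O[Si](C)(C)C(C)(C)C)cc1Oc1cc2cc(OC)c(OCc3ccccc3)cc2oc1=O
F6 | step 6 | methyl (2Z)-2-methoxybut-2-enoate | C/C=C(\OC)C(=O)OC
F7 | step 6 | (2Z)-2-methoxybut-2-enoic acid | C/C=C(\OC)C(=O)O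
F8 | step 6 | (2Z)-2-methoxybut-2-enoyl chloride | C/C=C(\OC)C(=O)Cl
F9 | step 9 | 4-{[7-(benzyloxy)-6-methoxy-2-oxochromen-3-yl]oxy}-2-hydroxy-5-methoxybenzaldehyde | COc1cc(C=O)c(O)cc1Oc1cc2cc(OC)c(OCc3ccccc3)cc2oc1=O
F10 | step 9 | ethyl (2E)-3-(4-{[7-(benzyloxy)-6-methoxy-2-oxochromen-3-yl]oxy}-2-hydroxy-5-methoxyphenyl)prop-2-enoate | CCOC(=O)/C=C/c1cc(OC)c(Oc2cc3cc(OC)c(OCc4ccccc4)cc3oc2=O)cc1O
F11 | step 3 | 5-(benzyloxy)-2-formyl-4-methoxyphenyl (acetyloxy)acetate | CC(=O)OCC(=O)Oc1cc(OCc2ccccc2)c(OC)cc1C=O
F12 | step 3 | 7-(benzyloxy)-6-methoxy-2-oxochromen-3-yl acetate | CC(=O)Oc1cc2cc(OC)c(OCc3ccccc3)cc2oc1=O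
A1 | alternative 1 | ethyl 3-(2,4-diacetoxy-5-methoxyphenyl)-3-hydroxy-2-[(6-methoxy-2-oxochromen-7-yl)oxy]propanoate (racemic, one diastereomer drawn) | CCOC(=O)[C@@H](Oc1cc2oc(=O)ccc2cc1OC)[C@H](O)c1cc(OC)c(OC(C)=O)cc1OC(C)=O
A2 | alternative 1 | ethyl diazoacetate | CCOC(=O)C=[N+]=[N-]
A3 | alternative 1 | 7-hydroxy-6-methoxychromen-2-one (scopoletin) | COc1cc2ccc(=O)oc2cc1O
A4 | alternative 1 | 4-formyl-6-methoxy-1,3-phenylene diacetate | COc1cc(C=O)c(OC(C)=O)cc1OC(C)=O
A5 | alternative 2 | 6-methoxy-3-[(6-methoxy-2-oxochromen-7-yl)oxy]-2-oxochromen-7-yl acetate | COc1cc2cc(Oc3cc4oc(=O)ccc4cc3OC)c(=O)oc2cc1OC(C)=O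
A6 | alternative 2 | (2E)-3-(4-{[7-(acetyloxy)-6-methoxy-2-oxochromen-3-yl]oxy}-3-methoxyphenyl)prop-2-enoic acid | COc1cc(/C=C/C(=O)O)ccc1Oc1cc2cc(OC)c(OC(C)=O)cc2oc1=O
A7 | alternative 3 | 7-(benzyloxy)-6-methoxy-3-[(6-methoxy-2-oxochromen-7-yl)oxy]chroman-2-one (racemic, one enantiomer drawn) | COc1cc2c(cc1OCc1ccccc1)OC(=O)[C@@H](Oc1cc3oc(=O)ccc3cc1OC)C2
A8 | alternative 3 | 6-(benzyloxy)-5-methoxy-2-[(6-methoxy-2-oxochromen-7-yl)oxy]-2,3-dihydro-1H-inden-1-one (racemic) | COc1cc2c(cc1OCc1ccccc1)C(=O)C(Oc1cc3oc(=O)ccc3cc1OC)C2
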